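## Retrosynthetic overview

1. Magnone B is the (2S,3R,4R)-oxolane with 2,3-trans and 3,4-cis substituents. The C4 aroyl group is unmasked late from a Z-configured exocyclic styrene, by hydroboration on the face away from the C3 arm followed by oxidation, so the labile cis ketone is made last.
2. The CH2OH arm at C3 comes from a gem-diester by loss of one ester (2,3-trans by equilibration) and reduction.
3. Structural feature used: in the oxolane ring O1–C2–C3–C4–C5, the benzylic ether carbon C2 adjoins C3. At the malonate level C3 is first the α-carbon of a Michael acceptor and then a carbanion. C4 and the ketone carbon are the two carbons of an alkyne whose CH2O unit is C5–O1.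
4. The only ring is therefore closed in one palladium cascade from propargyl alcohol, the trimethoxybenzylidene malonate and 4-iodo-1,2-dimethoxybenzene (bonds O1–C2, C3–C4, exocyclic C–aryl). A chiral bisphosphine on palladium is to select the C2 configuration.
5. The acceptor comes from 3,4,5-trimethoxybenzaldehyde and diethyl malonate.

Key step: step 2

Remark: the ring numbering used throughout is O1, C2 (trimethoxyphenyl), C3 (one-carbon arm), C4 (benzylidene or aroyl carbon), C5 (CH2).

Assumption: the sense of induction of the chiral ligand cannot be foretold. The ligand enantiomer that favours the required C2 configuration is chosen by screening.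

## Route

Step 1
Reactants: 1 3,4,5-trimethoxybenzaldehyde; 2 diethyl malonate
Product: 3 diethyl 2-(3,4,5-trimethoxybenzylidene)malonate
Conditions: piperidine (cat.), AcOH (cat.), toluene, reflux, Dean–Stark trap
Reagents that add atoms: none
Why: Knoevenagel condensation of a non-enolisable, unhindered aldehyde with an active methylene compound, driven to completion by azeotropic removal of water; the two ester groups are alike, so no alkene isomers can arise.

Step 2
Reactants: 3 diethyl 2-(3,4,5-trimethoxybenzylidene)malonate; 4 propargyl alcohol; 5 4-iodo-1,2-dimethoxybenzene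
Product: 8 diethyl (2R,4Z)-4-[(3,4-dimethoxyphenyl)methylidene]-2-(3,4,5-trimethoxyphenyl)oxolane-3,3-dicarboxylate, via potassium prop-2-yn-1-olate 6 (not isolated), via racemic oxa-Michael enolate 7 (not isolated)
Conditions: 4, KOt-Bu, THF, 0 °C; then 3, 5, Pd2(dba)3 (2.5 mol %), DTBM-SEGPHOS (6 mol %, using the enantiomer that gives 2R), THF–DMSO, 25 °C
Reagents that add atoms: none
Why: Proposed new method: alkoxide 6 adds reversibly to acceptor 3 (oxa-Michael addition, bond O1–C2), so the two enantiomers of enolate 7 interconvert through their components, while zerovalent palladium inserts into the C–I bond of 5 and the arylpalladium iodide so formed (divalent palladium) gives up iodide as KI and binds the alkyne of 7. The malonate carbon then attacks the internal alkyne carbon on the side away from the metal (anti carbopalladation, bond C3–C4, 5-exo-dig closure of the oxolane ring), and reductive elimination with retention joins the exocyclic carbon to the dimethoxyphenyl ring, which fixes the Z alkene with the aryl group on the C5 side, trans to C3. The closest known reaction type is the racemic palladium-mediated three-component coupling of propargyl alkoxides, arylidene malonates and aryl halides run with achiral phosphines such as dppe; only the chiral bisphosphine, which is to turn the cascade into a dynamic kinetic resolution, is new. The one new stereocentre, C2, is under catalyst control: the closure is irreversible and, with little catalyst present and a donor-rich aryl group loosening the adduct, slower than the retro-oxa-Michael step, so that (Curtin–Hammett situation) the product configuration is decided by the two diastereomeric closure transition states, in one of which the large P-aryl groups of the ligand should collide with the C2 aryl and ester groups of the folding chain. The step further needs closure to outrun aryl–alkynyl coupling and O-arylation, which the copper-free medium, the capture of the alkoxide by the acceptor and the tethered soft carbanion should secure, and 5-exo rather than 6-endo attack, which the three-atom link C2–O1–C5 between carbanion and alkyne secures.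

Step 3
Reactants: 8 diethyl (2R,4Z)-4-[(3,4-dimethoxyphenyl)methylidene]-2-(3,4,5-trimethoxyphenyl)oxolane-3,3-dicarboxylate
Product: 9 ethyl (2S,3S,4Z)-4-[(3,4-dimethoxyphenyl)methylidene]-2-(3,4,5-trimethoxyphenyl)oxolane-3-carboxylate (2,3-trans; C2 is spatially unchanged, its descriptor changes through the priority rules only)
Conditions: LiCl, H2O, DMSO, 150 °C
Reagents that add atoms: none
Why: Krapcho dealkoxycarbonylation: chloride dealkylates one ethyl ester, CO2 leaves and water protonates the resulting ester dienolate at its α-carbon C3, and since C3–H remains exchangeable in the hot, weakly basic medium the ester should settle trans to the C2 aryl group (thermodynamic control, 3S), with any cis isomer removed by chromatography.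

Step 4
Reactants: 9 ethyl (2S,3S,4Z)-4-[(3,4-dimethoxyphenyl)methylidene]-2-(3,4,5-trimethoxyphenyl)oxolane-3-carboxylate
Product: 10 [(2S,3R,4Z)-4-[(3,4-dimethoxyphenyl)methylidene]-2-(3,4,5-trimethoxyphenyl)oxolan-3-yl]methanol
Conditions: i-Bu2AlH, CH2Cl2, −78 → 0 °C
Reagents that add atoms: none
Why: Reduction of an ester to the primary alcohol with a Lewis-acidic aluminium hydride of low basicity, which should leave the enolisable C3 centre, the styrene and the benzylic ether untouched at low temperature (the descriptor at C3 becomes R through the priority rules only).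

Step 5
Reactants: 10 [(2S,3R,4Z)-4-[(3,4-dimethoxyphenyl)methylidene]-2-(3,4,5-trimethoxyphenyl)oxolan-3-yl]methanol
Product: 11 tert-butyl{[(2S,3R,4Z)-4-[(3,4-dimethoxyphenyl)methylidene]-2-(3,4,5-trimethoxyphenyl)oxolan-3-yl]methoxy}dimethylsilane
Conditions: TBSCl, imidazole, CH2Cl2, 0 °C → rt
Reagents that add atoms: tert-butyldimethylsilyl chloride, CC(C)(C)[Si](C)(C)Cl
Why: Imidazole-promoted silylation of an unhindered primary alcohol, which masks the hydroxy group against borane and the oxidant and enlarges the C3 arm that has to shield one face of the alkene.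

Step 6
Reactants: 11 tert-butyl{[(2S,3R,4Z)-4-[(3,4-dimethoxyphenyl)methylidene]-2-(3,4,5-trimethoxyphenyl)oxolan-3-yl]methoxy}dimethylsilane
Product: 13 (2S,3R,4R)-3-[(tert-butyldimethylsilyloxy)methyl]-4-[(S)-(3,4-dimethoxyphenyl)(hydroxy)methyl]-2-(3,4,5-trimethoxyphenyl)oxolane, via benzylic alkylborane 12 (not isolated)
Conditions: BH3·THF, THF, 0 °C → rt; then NaOH, H2O2, H2O, 0 °C
Reagents that add atoms: hydrogen peroxide, OO (carbinol oxygen); borane (as BH3·THF), B (boron stays only in 12)
Why: Hydroboration–oxidation of a trisubstituted styrene: steric and electronic bias both send boron to the exocyclic benzylic carbon and hydrogen to C4, the syn addition should take place on the ring face opposite to the adjacent CH2OTBS arm so that the new side chain comes out cis to that arm (4R), and peroxide oxidation with retention gives the S carbinol, a centre that is erased in the next step.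

Step 7
Reactants: 13 (2S,3R,4R)-3-[(tert-butyldimethylsilyloxy)methyl]-4-[(S)-(3,4-dimethoxyphenyl)(hydroxy)methyl]-2-(3,4,5-trimethoxyphenyl)oxolane
Product: 14 (2S,3R,4R)-3-[(tert-butyldimethylsilyloxy)methyl]-4-(3,4-dimethoxybenzoyl)-2-(3,4,5-trimethoxyphenyl)oxolane
Conditions: Dess–Martin periodinane, pyridine, CH2Cl2, 0 °C → rt
Reagents that add atoms: none
Why: Dess–Martin oxidation of a secondary benzylic alcohol under pyridine-buffered, near-neutral conditions, chosen so that the epimerisable C4 centre next to the new aryl ketone keeps its less stable 3,4-cis arrangement.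

Step 8
Reactants: 14 (2S,3R,4R)-3-[(tert-butyldimethylsilyloxy)methyl]-4-(3,4-dimethoxybenzoyl)-2-(3,4,5-trimethoxyphenyl)oxolane
Product: 15 Magnone B, (3,4-dimethoxyphenyl)[(3R,4R,5S)-4-(hydroxymethyl)-5-(3,4,5-trimethoxyphenyl)oxolan-3-yl]methanone (2S,3R,4R in the ring numbering used here)
Conditions: HF·pyridine, THF, 0 °C → rt
Reagents that add atoms: none
Why: Fluoride-mediated cleavage of a primary TBS ether under mildly acidic conditions (no free basic fluoride and no alcohol solvent), which should avoid enolisation at C4, retro-oxa-Michael opening and ketal formation between the cis hydroxymethyl group and the ketone.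

## Compound list

1 | 3,4,5-trimethoxybenzaldehyde | COc1cc(C=O)cc(OC)c1OC | starting material
2 | diethyl malonate | CCOC(=O)CC(=O)OCC | starting material
3 | diethyl 2-(3,4,5-trimethoxybenzylidene)malonate | CCOC(=O)C(=Cc1cc(OC)c(OC)c(OC)c1)C(=O)OCC | intermediate
4 | propargyl alcohol (prop-2-yn-1-ol) | OCC#C | starting material
5 | 4-iodo-1,2-dimethoxybenzene | COc1ccc(I)cc1OC | starting material
6 | potassium prop-2-yn-1-olate | [K+].[O-]CC#C | intermediate
7 | potassium enolate of diethyl 2-[(prop-2-yn-1-yloxy)(3,4,5-trimethoxyphenyl)methyl]malonate (racemic at the ether carbon, in equilibrium with 3 and 6) | [K+].CCOC(=O)[C-](C(=O)OCC)C(OCC#C)c1cc(OC)c(OC)c(OC)c1 | intermediate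
8 | diethyl (2R,4Z)-4-[(3,4-dimethoxyphenyl)methylidene]-2-(3,4,5-trimethoxyphenyl)oxolane-3,3-dicarboxylate | CCOC(=O)C1(C(=O)OCC)[C@@H](c2cc(OC)c(OC)c(OC)c2)OC/C1=C\c3ccc(OC)c(OC)c3 | intermediate
9 | ethyl (2S,3S,4Z)-4-[(3,4-dimethoxyphenyl)methylidene]-2-(3,4,5-trimethoxyphenyl)oxolane-3-carboxylate | COc1ccc(/C=C2\CO[C@H](c3cc(OC)c(OC)c(OC)c3)[C@H]2C(=O)OCC)cc1OC | intermediate
10 | [(2S,3R,4Z)-4-[(3,4-dimethoxyphenyl)methylidene]-2-(3,4,5-trimethoxyphenyl)oxolan-3-yl]methanol | COc1ccc(/C=C2\CO[C@H](c3cc(OC)c(OC)c(OC)c3)[C@H]2CO)cc1OC | intermediate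
11 | tert-butyl{[(2S,3R,4Z)-4-[(3,4-dimethoxyphenyl)methylidene]-2-(3,4,5-trimethoxyphenyl)oxolan-3-yl]methoxy}dimethylsilane | COc1ccc(/C=C2\CO[C@H](c3cc(OC)c(OC)c(OC)c3)[C@H]2CO[Si](C)(C)C(C)(C)C)cc1OC | intermediate
12 | (2S,3R,4R)-4-[(S)-boranyl(3,4-dimethoxyphenyl)methyl]-3-[(tert-butyldimethylsilyloxy)methyl]-2-(3,4,5-trimethoxyphenyl)oxolane | COc1ccc([C@@H](B)[C@H]2CO[C@H](c3cc(OC)c(OC)c(OC)c3)[C@H]2CO[Si](C)(C)C(C)(C)C)cc1OC | intermediate
13 | (2S,3R,4R)-3-[(tert-butyldimethylsilyloxy)methyl]-4-[(S)-(3,4-dimethoxyphenyl)(hydroxy)methyl]-2-(3,4,5-trimethoxyphenyl)oxolane | COc1ccc([C@@H](O)[C@H]2CO[C@H](c3cc(OC)c(OC)c(OC)c3)[C@H]2CO[Si](C)(C)C(C)(C)C)cc1OC | intermediate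
14 | (2S,3R,4R)-3-[(tert-butyldimethylsilyloxy)methyl]-4-(3,4-dimethoxybenzoyl)-2-(3,4,5-trimethoxyphenyl)oxolane | COc1ccc(C(=O)[C@H]2CO[C@H](c3cc(OC)c(OC)c(OC)c3)[C@H]2CO[Si](C)(C)C(C)(C)C)cc1OC | intermediate
15 | Magnone B | COc1ccc(C(=O)[C@H]2CO[C@H](c3cc(OC)c(OC)c(OC)c3)[C@H]2CO)cc1OC | target

## Step count and risks

Total step count: 8. Longest linear sequence: 8 steps (from 1 or 2 to 15).

**1. Step 2: weak enantioselection in the ring closure.**
- The C2 stereocentre lies on the side of the alkyne remote from the metal. The ligand may therefore discriminate too weakly between the two interconverting enolate enantiomers, and the diester would form with low enantiomeric purity.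
- A bulky ligand may also slow alkyne binding and let aryl–alkynyl coupling compete.
- The fallback uses known chemistry only. It sets out from 3, 4 and 5 and comes back at 10.
- The cascade is run with the achiral ligand dppe (Pd2(dba)3, KOt-Bu, THF–DMSO), which is the known racemic three-component coupling. It gives 8 together with its mirror image, the (2S,4Z)-diester ent-8 F1.
- The conditions of steps 3 and 4 applied to the racemate give 9 with the (2R,3R,4Z)-ester ent-9 F2, and then 10 with the (2R,3S,4Z)-alcohol ent-10 F3.
- The racemic primary alcohol is resolved by lipase-catalysed acylation (Burkholderia cepacia lipase, vinyl acetate, t-BuOMe, 30 °C), taken to about half conversion.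
- If the enzyme acylates the unwanted antipode, the (2R,3S,4Z)-acetate of ent-10 F4 is removed by chromatography and unreacted 10 goes on to step 5.
- If the enzyme prefers 10, the (2S,3R,4Z)-acetate of 10 F5 is isolated and cleaved with K2CO3 in MeOH to 10.
- The same enzymatic step can also polish material of partial enantiomeric purity from the chiral-ligand run.

**2. Step 6: poor facial selectivity of the borane addition.**
- The face that must be attacked also carries the more distant C2 aryl group, and the C3 arm may lie close to the alkene plane.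
- The fallback sets out from 11 and comes back at 14. It sets C4 by kinetic enolate protonation instead of by hydroboration.
- The unselective hydroboration–oxidation gives 13 along with the (2S,3R,4S)-configured (R)-carbinol F6.
- The mixture is oxidised as in step 7, without separation, to 14 and the 3,4-trans (2S,3R,4S)-ketone F7.
- KHMDS (THF, −78 °C) converts both ketones into the same potassium enolate F8.
- In this tetrasubstituted enolate, allylic 1,3-strain with the enolate substituents should turn the CH2OTBS arm pseudoaxial over one face.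
- A bulky proton source (2,6-di-tert-butyl-4-methylphenol, −78 °C) should then protonate C4 from the open face and give the contra-thermodynamic 3,4-cis ketone 14.

**3. Step 3: three possible failures of the hot anionic decarboxylation.**
- γ-Protonation of the dienolate may move the alkene into conjugation with the ester.
- Reversible β-elimination and re-addition of O1 at the C3 anion may erode the C2 configuration.
- Equilibration to the 2,3-trans ester may be incomplete.
- The fallback sets out from 8 and comes back at 9. It avoids any C3 anion during the carbon–carbon cleavage.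
- One ester is saponified at room temperature (KOH, one equivalent, EtOH–H2O, then dilute acid), while C3 is still quaternary. The less hindered ester, trans to the C2 aryl group, should react and give the (2R,3R,4Z)-half-acid F9.
- Heating F9 in toluene or xylene (100–130 °C) without salt or base should release CO2 through the cyclic six-membered transition state of malonic half-esters. The neutral ketene hemiacetal so formed tautomerises to 9.
- A brief treatment with catalytic DBU in toluene is used only if the cis ester predominates.

## Further compounds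

F1 | step 2 | diethyl (2S,4Z)-4-[(3,4-dimethoxyphenyl)methylidene]-2-(3,4,5-trimethoxyphenyl)oxolane-3,3-dicarboxylate (ent-8) | CCOC(=O)C1(C(=O)OCC)[C@H](c2cc(OC)c(OC)c(OC)c2)OC/C1=C\c3ccc(OC)c(OC)c3
F2 | step 2 | ethyl (2R,3R,4Z)-4-[(3,4-dimethoxyphenyl)methylidene]-2-(3,4,5-trimethoxyphenyl)oxolane-3-carboxylate (ent-9) | COc1ccc(/C=C2\CO[C@@H](c3cc(OC)c(OC)c(OC)c3)[C@@H]2C(=O)OCC)cc1OC
F3 | step 2 | [(2R,3S,4Z)-4-[(3,4-dimethoxyphenyl)methylidene]-2-(3,4,5-trimethoxyphenyl)oxolan-3-yl]methanol (ent-10) | COc1ccc(/C=C2\CO[C@@H](c3cc(OC)c(OC)c(OC)c3)[C@@H]2CO)cc1OC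
F4 | step 2 | [(2R,3S,4Z)-4-[(3,4-dimethoxyphenyl)methylidene]-2-(3,4,5-trimethoxyphenyl)oxolan-3-yl]methyl acetate (acetate of ent-10) | COc1ccc(/C=C2\CO[C@@H](c3cc(OC)c(OC)c(OC)c3)[C@@H]2COC(C)=O)cc1OC
F5 | step 2 | [(2S,3R,4Z)-4-[(3,4-dimethoxyphenyl)methylidene]-2-(3,4,5-trimethoxyphenyl)oxolan-3-yl]methyl acetate (acetate of 10) | COc1ccc(/C=C2\CO[C@H](c3cc(OC)c(OC)c(OC)c3)[C@H]2COC(C)=O)cc1OC
F6 | step 6 | (2S,3R,4S)-3-[(tert-butyldimethylsilyloxy)methyl]-4-[(R)-(3,4-dimethoxyphenyl)(hydroxy)methyl]-2-(3,4,5-trimethoxyphenyl)oxolane | COc1ccc([C@H](O)[C@@H]2CO[C@H](c3cc(OC)c(OC)c(OC)c3)[C@H]2CO[Si](C)(C)C(C)(C)C)cc1OC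
F7 | step 6 | (2S,3R,4S)-3-[(tert-butyldimethylsilyloxy)methyl]-4-(3,4-dimethoxybenzoyl)-2-(3,4,5-trimethoxyphenyl)oxolane (3,4-trans ketone) | COc1ccc(C(=O)[C@@H]2CO[C@H](c3cc(OC)c(OC)c(OC)c3)[C@H]2CO[Si](C)(C)C(C)(C)C)cc1OC
F8 | step 6 | potassium enolate of 14 and F7 (C4=C(OK)Ar, aryl group drawn on the C5 side) | COc1ccc(/C([O-])=C2\CO[C@H](c3cc(OC)c(OC)c(OC)c3)[C@H]2CO[Si](C)(C)C(C)(C)C)cc1OC.[K+]
F9 | step 3 | (2R,3R,4Z)-4-[(3,4-dimethoxyphenyl)methylidene]-3-(ethoxycarbonyl)-2-(3,4,5-trimethoxyphenyl)oxolane-3-carboxylic acid | COc1ccc(/C=C2\CO[C@H](c3cc(OC)c(OC)c(OC)c3)[C@@]2(C(=O)OCC)C(=O)O)cc1OC
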